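**Plan**
1. Locants (hydroazulene numbering). Ring A is the cyclopentene C1–C5 (C3=C4, methyl on C4). Ring B is C1, C5, C6(OH), C7, C8, C9(OAc), C10(=C18H2). The side chain is C11(H)(C19H3)–C12H2–C13H=C14H–C15(OH)Me2. β is the face carrying O6, C11 and O9; H5 is β and H1 is α, so the A/B fusion is trans.
2. Cuts: O9–acetyl; C13=C14 (cross metathesis); C12–C13 (vinyl 1,4-addition to the α-methylene-γ-lactone O6–C19(=O)–C11(=C12H2), whose carbonyl C19 later becomes the C11 methyl); C6–C7 (closes ring B); C7=C11 (metathesis of a temporary lactone); C8–C9 (allylboration); C4–CH3; C1–C10 and C5–C6 (three-component coupling).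
3. Enabling feature: on ring B, O9 and C11 are 1,3-cis and O6 is cis to C11. C9–O9–C19(=O)–C11=C7–C8 can therefore be tied as a six-membered unsaturated lactone that carries an allylic bromide on C12 and holds the C6 aldehyde over one face of C7.
4. Forward order: ring A from a cyclopentenone, then the temporary six-membered lactone, then ring B by reductive allylation C7→C6 with acyl shift O9→O6. The lactone is removed again by reducing C19 to CH3.
5. Stereochemistry: C1 and C5 come from the silyloxy stereocentre of enone 4 (anti, anti; the centre is then deleted). C9 is set by catalyst-controlled allylboration. C7 is relayed from C9 through the lactone tether. C6 comes from the closed metal-bridged transition state, C11 from convex-face protonation, and the E-alkene C13=C14 from metathesis.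

Key step: step 11

Assumption 1: enone 4 (a prostaglandin building block), acid 17, allylboronic acid pinacol ester and the (R)-phosphoric acid of step 6 are taken as catalogue compounds.
Assumption 2: the (R)-phosphoric acid is taken to deliver the allyl group to the Re face of enal 14, as with other conjugated aldehydes. If the sense were opposite, the antipodal catalyst would be used.

Step 1
Reactants: 1 3,3-diethoxyprop-1-ene (acrolein diethyl acetal)
Product: 3 2-bromo-3,3-diethoxyprop-1-ene, via dibromide 2 (not isolated)
Conditions: Br2, CH2Cl2, −78 to 0 °C; then KOt-Bu, THF, 0 °C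
Reagents that add atoms: bromine BrBr
Why: Bromination–dehydrobromination, in which Br2 adds to the vinyl group and E2 loss of HBr through the acidified C–H next to the acetal should give the 2-bromoalkene, no stereocentre being carried on.

Step 2
Reactants: 3 2-bromo-3,3-diethoxyprop-1-ene; 4 (R)-4-(tert-butyldimethylsilyloxy)cyclopent-2-en-1-one
Product: 8 (2S,3S,4R)-4-(tert-butyldimethylsilyloxy)-3-(3,3-diethoxyprop-1-en-2-yl)-2-(hydroxymethyl)cyclopentan-1-one, via vinyllithium 5 (not isolated), via vinylcopper 6 (not isolated), via copper enolate 7 (not isolated)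
Conditions: 3, t-BuLi (2 equiv), Et2O, −78 °C; CuI, PBu3, −78 °C; 4, −78 °C; CH2O (gas from cracked paraformaldehyde), THF, −78 °C; aq NH4Cl
Reagents that add atoms: formaldehyde C=O
Why: Three-component coupling (alkenylcopper conjugate addition, then aldol trapping), in which the copper reagent should add to C1 anti to the C2 silyloxy group and formaldehyde should enter at C5 anti to the new C1 substituent, fixing the trans C1/C5 pair in absolute terms.

Step 3
Reactants: 8 hydroxymethyl ketone
Product: 10 (4S,5S)-5-[(tert-butyldimethylsilyloxy)methyl]-4-(3,3-diethoxyprop-1-en-2-yl)cyclopent-2-en-1-one, via bis-silyl ether 9 (not isolated)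
Conditions: TBSCl, imidazole, CH2Cl2, 0 to 25 °C; then DBU, 0 °C, short contact
Reagents that add atoms: tert-butyldimethylsilyl chloride CC(C)(C)[Si](C)(C)Cl
Why: Silylation of the primary alcohol followed by E1cB loss of the ring silyloxy group after deprotonation at the unhindered C3 should give the cyclopentenone, with C5 (α to the ketone) staying in its favoured trans arrangement.

Step 4
Reactants: 10 cyclopentenone
Product: 12 (4S,5S)-5-[(tert-butyldimethylsilyloxy)methyl]-4-(3,3-diethoxyprop-1-en-2-yl)cyclopent-1-en-1-yl trifluoromethanesulfonate, via lithium enolate 11 (not isolated)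
Conditions: LiBH(s-Bu)3, THF, −78 °C; then PhNTf2, −78 to 0 °C
Reagents that add atoms: N-phenylbis(trifluoromethanesulfonimide) O=S(=O)(N(c1ccccc1)S(=O)(=O)C(F)(F)F)C(F)(F)F
Why: Conjugate reduction with enolate trapping, in which 1,4-hydride delivery to the β-unsubstituted enone should give the C3=C4 enolate regiospecifically and O-sulfonylation should fix the double bond where the target has it, leaving C1 and C5 untouched.

Step 5
Reactants: 12 enol triflate
Product: 14 2-[(1S,2R)-2-[(tert-butyldimethylsilyloxy)methyl]-3-methylcyclopent-3-en-1-yl]prop-2-enal, via methylcyclopentene acetal 13 (not isolated)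
Conditions: MeMgBr, Fe(acac)3 (5 mol %), THF/NMP, −20 °C; crude product, PPTS, acetone/H2O, 25 °C
Reagents that add atoms: methylmagnesium bromide C[Mg]Br; water O
Why: Iron-catalysed Kumada-type coupling of the alkenyl triflate should install the C4 methyl group without moving the double bond, and mild hydrolysis of the allylic acetal, faster than cleavage of the primary silyl ether, should unmask the 2-substituted acrolein.

Step 6
Reactants: 14 enal
Product: 16 (3R)-2-[(1S,2R)-2-[(tert-butyldimethylsilyloxy)methyl]-3-methylcyclopent-3-en-1-yl]hexa-1,5-dien-3-ol, via borate ester 15 (not isolated)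
Conditions: allylboronic acid pinacol ester, (R)-3,3'-bis(2,4,6-triisopropylphenyl)-1,1'-binaphthyl-2,2'-diyl hydrogen phosphate (5 mol %), toluene, −30 °C; aqueous work-up
Reagents that add atoms: allylboronic acid pinacol ester C=CCB1OC(C)(C)C(C)(C)O1
Why: Brønsted-acid-catalysed asymmetric allylboration through a closed chair transition state, in which the chiral phosphate should direct the allyl group to the Re face of the conjugated aldehyde and set C9 as R under catalyst control.

Step 7
Reactants: 16 homoallylic alcohol; 17 2-(bromomethyl)prop-2-enoic acid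
Product: 18 (3R)-2-[(1S,2R)-2-[(tert-butyldimethylsilyloxy)methyl]-3-methylcyclopent-3-en-1-yl]hexa-1,5-dien-3-yl 2-(bromomethyl)prop-2-enoate
Conditions: DCC, DMAP (3 mol %), CH2Cl2, −20 to 0 °C
Reagents that add atoms: none
Why: Steglich esterification with retention at C9, low temperature and a trace of DMAP keeping the allylic bromide from being displaced.

Step 8
Reactants: 18 triene ester
Product: 19 (6R)-3-(bromomethyl)-6-{1-[(1S,2R)-2-[(tert-butyldimethylsilyloxy)methyl]-3-methylcyclopent-3-en-1-yl]ethenyl}-5,6-dihydro-2H-pyran-2-one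
Conditions: second-generation Grubbs catalyst (5 mol %), CH2Cl2 (0.005 M), 40 °C
Reagents that add atoms: none
Why: Ring-closing metathesis should start at the only monosubstituted alkene and close the six-membered unsaturated lactone on the acrylate, while the hindered C10=C18 and the trisubstituted ring A alkene stay out, and the ring forces C8 and C19 cis on C7=C11.

Step 9
Reactants: 19 silyl ether
Product: 20 (6R)-3-(bromomethyl)-6-{1-[(1S,2R)-2-(hydroxymethyl)-3-methylcyclopent-3-en-1-yl]ethenyl}-5,6-dihydro-2H-pyran-2-one
Conditions: aq HF (48 %), MeCN, 0 °C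
Reagents that add atoms: none
Why: Acidic fluoride desilylation should free the primary alcohol without any nucleophilic amine or base that would attack the allylic bromide or the unsaturated lactone.

Step 10
Reactants: 20 primary alcohol
Product: 21 (1R,5S)-5-{1-[(2R)-5-(bromomethyl)-6-oxo-3,6-dihydro-2H-pyran-2-yl]ethenyl}-2-methylcyclopent-2-ene-1-carbaldehyde
Conditions: Dess–Martin periodinane, NaHCO3, CH2Cl2, 0 °C; used at once
Reagents that add atoms: none
Why: Buffered Dess–Martin oxidation should give the β,γ-unsaturated aldehyde under neutral conditions, so that C5 is not epimerised and C3=C4 does not move into conjugation.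

Step 11
Reactants: 21 bromo aldehyde
Product: 24 (1S,5R,6S,7R,9R)-9-hydroxy-α-methylene-γ-lactone (O6–C19(=O)–C11(=C12H2)–C7 cis-fused on the β face of the trans-hydroazulene), via allylchromium species 22 (not isolated), via bridged hydroxy lactone 23 (not isolated)
Conditions: CrCl2 (6 equiv), THF, 25 °C, slow addition of 21 (final 0.005 M); H2O; then camphorsulfonic acid (5 mol %), CH2Cl2, 25 °C
Reagents that add atoms: none
Why: CrCl2 reduces the allylic C12–Br bond in two one-electron steps to the ester-substituted allylchromium species 22, whose γ-carbon C7 adds to the C6 aldehyde through a closed, chromium-bridged six-membered transition state (intramolecular Nozaki–Hiyama allylation; the closest known type is the metal-promoted cyclisation of ω-formyl 2-(bromomethyl)acrylates to carbocycle-fused α-methylene lactones). Ring B closes 7-exo-trig at the carbonyl carbon with C11 left outside the new ring, and the trivalent chromium alkoxide on O6 then adds 5-exo-trig to the lactone carbonyl C19 and expels O9, so that the bridged six-membered lactone 23 is exchanged for the less strained cis-fused five-membered lactone 24 and O9–H is set free. C7 is controlled by C9, because the chain C10–C1–C5–C6 hangs pseudoaxially from C9 of the half-chair lactone and can reach only the face of C7=C11 syn to it, which matches the 1,3-cis relation of O9 and C11 in the target. C6 is controlled by the closed transition state, in which O6 must stay gauche to C11 to remain bound to the chromium on C12, so O6 ends cis to C11 and pseudoequatorial (anti to C1) in a twist-chair that accommodates the trans A/B fusion (torsion C10–C1–C5–C6 near 85 degrees, sp2 C10 on the axis position). The step needs γ- over α-attack, aldehyde over ester chemoselectivity, cyclisation over oligomerisation and no enolisation of the aldehyde; these are secured by the inherent γ-selectivity of allylchromium reagents, their inertness to esters, slow addition at high dilution and the non-basic medium.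

Step 12
Reactants: 24 α-methylene lactone
Product: 26 (1S,5R,6S,7R,9R,11S)-11-allyl-γ-lactone (H11 on the face of H6 and H7, the C12H2–C13H=CH2 chain on the concave face), via magnesium enolate 25 (not isolated)
Conditions: vinylmagnesium bromide (3.5 equiv), CuI (20 mol %), THF, −78 to −40 °C; aq NH4Cl at −78 °C
Reagents that add atoms: vinylmagnesium bromide C=C[Mg]Br
Why: Copper-catalysed 1,4-addition to the exocyclic enoate should form C12–C13, and kinetic protonation of enolate 25 from the convex face of the cis-fused bicycle should place H11 there, which is the 11S configuration of the target once C19 has become the methyl group.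

Step 13
Reactants: 26 lactone
Product: 27 lactol (O6–C19H(OH), mixture of anomers)
Conditions: i-Bu2AlH (3.2 equiv), CH2Cl2, −78 °C; aq potassium sodium tartrate
Reagents that add atoms: none
Why: Partial reduction of a γ-lactone by i-Bu2AlH should stop at the aluminium lactolate at −78 °C and leave the alkenes and C11 untouched.

Step 14
Reactants: 27 lactol
Product: 28 (E)-C19 tosylhydrazone of the open 6,9-dihydroxy aldehyde
Conditions: TsNHNH2, THF, 25 °C
Reagents that add atoms: 4-methylbenzenesulfonohydrazide Cc1ccc(cc1)S(=O)(=O)NN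
Why: Hydrazone condensation through the open hydroxy aldehyde form of the lactol should proceed under nearly neutral conditions that do not enolise C11.

Step 15
Reactants: 28 tosylhydrazone
Product: 30 (1S,5R,6S,7R,9R,11S)-6,9-diol with the side chain C11(H)(CH3)–CH2–CH=CH2, via alkyl diazene 29 (not isolated)
Conditions: catecholborane (5 equiv), CHCl3, −10 °C; then NaOAc·3H2O, reflux
Reagents that add atoms: none
Why: Tosylhydrazone reduction (a mild Wolff–Kishner variant), in which hydride addition to C=N, loss of sulfinate and extrusion of N2 from diazene 29 should turn C19 into the C11 methyl group, uncatalysed catecholborane not hydroborating the alkenes at this temperature.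

Step 16
Reactants: 30 diol; 31 2-methylbut-3-en-2-ol
Product: 32 (1S,5R,6S,7R,9R,11S,13E)-6,9,15-triol
Conditions: 31 (10 equiv), second-generation Hoveyda–Grubbs catalyst (5 mol %), CH2Cl2, 40 °C
Reagents that add atoms: none
Why: Cross metathesis of the only monosubstituted alkene with an excess of the hindered tertiary allylic alcohol, which hardly homodimerises, should give the E-alkene under thermodynamic control.

Step 17
Reactants: 32 triol
Product: 33 target CNP0312076.1
Conditions: Ac2O (1.2 equiv), pyridine, CH2Cl2, 0 °C
Reagents that add atoms: acetic anhydride CC(=O)OC(C)=O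
Why: Rate-controlled acylation, in which the allylic O9–H flanked by CH2 and an sp2 carbon should react much faster than O6–H, flanked by two branched methines, and than the tertiary O15–H.

**Compound list**
1 | 3,3-diethoxyprop-1-ene | C=CC(OCC)OCC | starting material
2 | 2,3-dibromo-1,1-diethoxypropane (racemic) | BrCC(Br)C(OCC)OCC | intermediate
3 | 2-bromo-3,3-diethoxyprop-1-ene | C=C(Br)C(OCC)OCC | intermediate
4 | (R)-4-(tert-butyldimethylsilyloxy)cyclopent-2-en-1-one | O=C1C=C[C@H](O[Si](C)(C)C(C)(C)C)C1 | starting material
5 | (3,3-diethoxyprop-1-en-2-yl)lithium | [Li]C(=C)C(OCC)OCC | intermediate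
6 | (3,3-diethoxyprop-1-en-2-yl)copper (PBu3 complex) | [Cu]C(=C)C(OCC)OCC | intermediate
7 | copper enolate after 1,4-addition | C=C([C@H]1[C@H](O[Si](C)(C)C(C)(C)C)CC(O[Cu])=C1)C(OCC)OCC | intermediate
8 | (2S,3S,4R)-hydroxymethyl ketone | C=C([C@H]1[C@H](O[Si](C)(C)C(C)(C)C)CC(=O)[C@@H]1CO)C(OCC)OCC | intermediate
9 | bis-silyl ether of 8 | C=C([C@H]1[C@H](O[Si](C)(C)C(C)(C)C)CC(=O)[C@@H]1CO[Si](C)(C)C(C)(C)C)C(OCC)OCC | intermediate
10 | (4S,5S)-cyclopentenone | C=C([C@H]1C=CC(=O)[C@@H]1CO[Si](C)(C)C(C)(C)C)C(OCC)OCC | intermediate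
11 | lithium C3=C4 enolate | C=C([C@H]1CC=C(O[Li])[C@@H]1CO[Si](C)(C)C(C)(C)C)C(OCC)OCC | intermediate
12 | (4S,5S)-enol triflate | C=C([C@H]1CC=C(OS(=O)(=O)C(F)(F)F)[C@@H]1CO[Si](C)(C)C(C)(C)C)C(OCC)OCC | intermediate
13 | (1S,5R)-methylcyclopentene acetal | C=C([C@H]1CC=C(C)[C@@H]1CO[Si](C)(C)C(C)(C)C)C(OCC)OCC | intermediate
14 | (1S,5R)-enal | C=C([C@H]1CC=C(C)[C@@H]1CO[Si](C)(C)C(C)(C)C)C=O | intermediate
15 | pinacol borate ester of 16 | C=C([C@H]1CC=C(C)[C@@H]1CO[Si](C)(C)C(C)(C)C)[C@@H](CC=C)OB1OC(C)(C)C(C)(C)O1 | intermediate
16 | (1S,5R,9R)-homoallylic alcohol | C=C([C@H]1CC=C(C)[C@@H]1CO[Si](C)(C)C(C)(C)C)[C@@H](CC=C)O | intermediate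
17 | 2-(bromomethyl)prop-2-enoic acid | C=C(CBr)C(=O)O | starting material
18 | (1S,5R,9R)-2-(bromomethyl)acrylate ester | C=C([C@H]1CC=C(C)[C@@H]1CO[Si](C)(C)C(C)(C)C)[C@@H](CC=C)OC(=O)C(=C)CBr | intermediate
19 | (1S,5R,9R)-3-(bromomethyl)dihydropyranone, silyl ether | C=C([C@H]1CC=C(C)[C@@H]1CO[Si](C)(C)C(C)(C)C)[C@H]1CC=C(CBr)C(=O)O1 | intermediate
20 | (1S,5R,9R)-3-(bromomethyl)dihydropyranone, primary alcohol | C=C([C@H]1CC=C(C)[C@@H]1CO)[C@H]1CC=C(CBr)C(=O)O1 | intermediate
21 | (1S,5R,9R)-bromo aldehyde | C=C([C@H]1CC=C(C)[C@@H]1C=O)[C@H]1CC=C(CBr)C(=O)O1 | intermediate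
22 | allylchromium dichloride species | C=C([C@H]1CC=C(C)[C@@H]1C=O)[C@H]1CC=C(C[Cr](Cl)Cl)C(=O)O1 | intermediate
23 | bridged 6-hydroxy α-methylene-δ-lactone (formed as its chromium alkoxide) | C=C1[C@H]2CC=C(C)[C@@H]2[C@@H](O)[C@@H]3C[C@H]1OC(=O)C3=C | intermediate
24 | (1S,5R,6S,7R,9R)-9-hydroxy α-methylene-γ-lactone | C=C1[C@H]2CC=C(C)[C@@H]2[C@H]3OC(=O)C(=C)[C@H]3C[C@H]1O | intermediate
25 | bis(bromomagnesium) enolate alkoxide | C=C1[C@H]2CC=C(C)[C@@H]2[C@H]3OC(O[Mg]Br)=C(CC=C)[C@H]3C[C@H]1O[Mg]Br | intermediate
26 | (11S)-11-allyl γ-lactone | C=C1[C@H]2CC=C(C)[C@@H]2[C@H]3OC(=O)[C@@H](CC=C)[C@H]3C[C@H]1O | intermediate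
27 | lactol (anomers) | C=C1[C@H]2CC=C(C)[C@@H]2[C@H]3OC(O)[C@@H](CC=C)[C@H]3C[C@H]1O | intermediate
28 | C19 tosylhydrazone | C=C1[C@H]2CC=C(C)[C@@H]2[C@@H](O)[C@@H]([C@@H](/C=N/NS(=O)(=O)c3ccc(C)cc3)CC=C)C[C@H]1O | intermediate
29 | C19 alkyl diazene | C=C1[C@H]2CC=C(C)[C@@H]2[C@@H](O)[C@@H]([C@@H](CN=N)CC=C)C[C@H]1O | intermediate
30 | 6,9-diol with pent-4-en-2-yl side chain | C=C1[C@H]2CC=C(C)[C@@H]2[C@@H](O)[C@@H]([C@@H](C)CC=C)C[C@H]1O | intermediate
31 | 2-methylbut-3-en-2-ol | C=CC(C)(C)O | starting material
32 | 6,9,15-triol | C=C1[C@H]2CC=C(C)[C@@H]2[C@@H](O)[C@@H]([C@@H](C)C/C=C/C(C)(C)O)C[C@H]1O | intermediate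
33 | CNP0312076.1 | C=C1[C@H]2CC=C(C)[C@@H]2[C@@H](O)[C@@H]([C@@H](C)C/C=C/C(C)(C)O)C[C@H]1OC(C)=O | target

**Count:** 17 steps in total. The longest linear sequence is 17 steps (1 → 33), or 16 counted from enone 4.

**Steps most likely to fail**

Step 11. Protonation or dimerisation of the allylchromium species, or oligomerisation, may outrun closure through the bridged transition state, and the acyl shift may stop halfway. The fallback closes the same bond by a radical instead of a polar event. It sets out from 16 and comes back at 24.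
- Alcohol 16 is acylated with acryloyl chloride and Et3N to the acrylate ester F1.
- Ring-closing metathesis gives the unsubstituted dihydropyranone F2, aq HF gives the primary alcohol F3, and buffered Dess–Martin oxidation gives the aldehyde F4.
- SmI2 with t-BuOH in THF at high dilution forms the C6 ketyl radical. This should add 7-exo-trig to C7 on the face dictated by the tether, with samarium bridging O6 and the lactone carbonyl.
- After protonation and the same O9→O6 acyl shift, the saturated hydroxy γ-lactone F5 results.
- α-Methylenation follows: LDA (2.2 equiv) and dimethylmethyleneammonium iodide give the Mannich base F6, then MeI and NaHCO3 lead to 24.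

Step 12. Facial selectivity in the protonation of enolate 25 may erode, or C11 may later epimerise toward the more stable exo isomer. The fallback exchanges the roles of the two carbons on C11, so that the configuration needed is the thermodynamic one. It sets out from 24 and comes back at 30.
- NaBH4 in MeOH reduces the exocyclic enoate 1,4, and DBU equilibrates the product to the exo-methyl γ-lactone F7. The former methylene carbon is now C19 and the carbonyl is C12.
- i-Bu2AlH gives the lactol F8, and Ph3P=CHOMe (excess) gives the enol ether F9.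
- PPTS in wet THF gives the six-membered lactol F10.
- Ph3P=CH2 opens F10 to the C12H2–C13H=CH2 chain of 30.

Step 4. 1,2-Reduction of the enone may compete with 1,4-delivery, or proton transfer within the enolate may precede sulfonylation. The fallback brings in the methyl group as a nucleophile and moves the double bond by allylic transposition. It sets out from 10 and comes back at 13.
- MeLi with CeCl3 adds 1,2 to give the tertiary allylic alcohol F11.
- SOCl2 and pyridine in Et2O give, with allylic shift, the secondary allylic chloride F12 (C2–Cl, C3=C4–CH3).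
- LiBHEt3 displaces the chloride at the less hindered C2 to give 13.

Further compounds
F1 | step 11 | (1S,5R,9R)-acrylate ester of 16 | C=C([C@H]1CC=C(C)[C@@H]1CO[Si](C)(C)C(C)(C)C)[C@@H](CC=C)OC(=O)C=C
F2 | step 11 | (1S,5R,9R)-5,6-dihydropyran-2-one, silyl ether | C=C([C@H]1CC=C(C)[C@@H]1CO[Si](C)(C)C(C)(C)C)[C@H]1CC=CC(=O)O1
F3 | step 11 | (1S,5R,9R)-5,6-dihydropyran-2-one, primary alcohol | C=C([C@H]1CC=C(C)[C@@H]1CO)[C@H]1CC=CC(=O)O1
F4 | step 11 | (1S,5R,9R)-5,6-dihydropyran-2-one, aldehyde | C=C([C@H]1CC=C(C)[C@@H]1C=O)[C@H]1CC=CC(=O)O1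
F5 | step 11 | (1S,5R,6S,7R,9R)-9-hydroxy γ-lactone without C12 | C=C1[C@H]2CC=C(C)[C@@H]2[C@H]3OC(=O)C[C@H]3C[C@H]1O
F6 | step 11 | α-(dimethylaminomethyl) γ-lactone | C=C1[C@H]2CC=C(C)[C@@H]2[C@H]3OC(=O)[C@H](CN(C)C)[C@H]3C[C@H]1O
F7 | step 12 | exo-methyl γ-lactone (carbonyl = C12) | C=C1[C@H]2CC=C(C)[C@@H]2[C@H]3OC(=O)[C@H](C)[C@H]3C[C@H]1O
F8 | step 12 | five-membered lactol (anomers) | C=C1[C@H]2CC=C(C)[C@@H]2[C@H]3OC(O)[C@H](C)[C@H]3C[C@H]1O
F9 | step 12 | methyl enol ether (E/Z mixture) | C=C1[C@H]2CC=C(C)[C@@H]2[C@@H](O)[C@@H]([C@@H](C)C=COC)C[C@H]1O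
F10 | step 12 | six-membered lactol (anomers) | C=C1[C@H]2CC=C(C)[C@@H]2[C@H]3OC(O)C[C@H](C)[C@H]3C[C@H]1O
F11 | step 4 | tertiary allylic alcohol | C=C([C@H]1C=C[C@](C)(O)[C@@H]1CO[Si](C)(C)C(C)(C)C)C(OCC)OCC
F12 | step 4 | secondary allylic chloride | C=C([C@H]1[C@H](Cl)C=C(C)[C@@H]1CO[Si](C)(C)C(C)(C)C)C(OCC)OCC
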